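1. The target is cut first at the C-1'–C-7' bond: the (E)-propenol arm goes on last, at the only unhindered C–H of ring B (the benzene ring of the benzofuran), by C–H borylation and Suzuki coupling. The C-9 CH2OH is traced back to an (E)-propenyl group on C-8 (ozonolysis, reduction).
2. Key disconnection: ring C (the dihydrofuran) is opened at O–C-4' and at C-7–C-8 together. This leads to an acyclic (Z)-allylic 3,4,5-trimethoxybenzyl ether whose ring B carries fluorine at C-4'.
3. Enabling feature: C-7 is benzylic and already bonded to the ring oxygen; C-8 becomes the γ-carbon of an allyl unit once C-9 is an alkene carbon; O–C-4' lies ortho to the C-8-bearing C-3'. A [2,3]-Wittig shift of the O–C-7 carbanion therefore makes C-7–C-8 and frees exactly the alkoxide that can close ring C by SNAr at C-4'–F.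
4. Both stereocentres derive from (S)-but-3-yn-2-ol by 1,3-chirality transfer across the (Z)-alkene. The ether is assembled by Sonogashira coupling, O-benzylation and Lindlar reduction.
5. Ring order: rings A (trimethoxyphenyl) and B are bought as arenes; ring C is the only ring formed, in step 4.

Key step: step 4

Remark (assumption): the neolignan locants C-7, C-8, C-3', C-4' and C-1' are C-2, C-3, C-3a, C-7a and C-5 of the 2,3-dihydro-1-benzofuran names used below, and the four building blocks, including (2E)-3-iodoprop-2-en-1-ol, are taken as catalogue chemicals.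

Step 1
Reactants: 1 1-bromo-2-fluoro-3-methoxybenzene; 2 (2S)-but-3-yn-2-ol
Product: 3 (2S)-4-(2-fluoro-3-methoxyphenyl)but-3-yn-2-ol
Conditions: PdCl2(PPh3)2 (2 mol%), CuI (4 mol%), Et3N, THF, 60 °C
Reagents that add atoms: none
Why: Sonogashira coupling of an aryl bromide with a terminal alkyne tolerates the free hydroxyl and the C–F bond and leaves the purchased (S)-carbinol centre untouched.

Step 2
Reactants: 3 (2S)-4-(2-fluoro-3-methoxyphenyl)but-3-yn-2-ol; 4 5-(chloromethyl)-1,2,3-trimethoxybenzene
Product: 5 5-({[(2S)-4-(2-fluoro-3-methoxyphenyl)but-3-yn-2-yl]oxy}methyl)-1,2,3-trimethoxybenzene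
Conditions: NaH, Bu4NI (cat.), THF/DMF, 0 °C to rt
Reagents that add atoms: none
Why: Williamson etherification of the secondary propargylic alcohol with a reactive benzylic chloride (iodide catalysis) takes place at oxygen and leaves the stereocentre and the unactivated C–F bond untouched.

Step 3
Reactants: 5 5-({[(2S)-4-(2-fluoro-3-methoxyphenyl)but-3-yn-2-yl]oxy}methyl)-1,2,3-trimethoxybenzene
Product: 6 5-({[(2S,3Z)-4-(2-fluoro-3-methoxyphenyl)but-3-en-2-yl]oxy}methyl)-1,2,3-trimethoxybenzene
Conditions: H2 (1 atm), Pd/CaCO3 poisoned with Pb(OAc)2 (Lindlar catalyst), quinoline, EtOAc, rt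
Reagents that add atoms: none
Why: Lindlar semihydrogenation adds H2 syn to the alkyne and should stop at the (Z)-alkene, the geometry needed in step 4 for syn selectivity and clean chirality transfer, while the benzyl ether and the C–F bond are inert.

Step 4
Reactants: 6 5-({[(2S,3Z)-4-(2-fluoro-3-methoxyphenyl)but-3-en-2-yl]oxy}methyl)-1,2,3-trimethoxybenzene
Product: 8 (2R,3R)-7-methoxy-3-[(1E)-prop-1-en-1-yl]-2-(3,4,5-trimethoxyphenyl)-2,3-dihydro-1-benzofuran, via lithium alkoxide 7 (not isolated)
Conditions: n-BuLi (1.1 equiv), THF, −78 to −40 °C; then KN(SiMe3)2 (1.2 equiv), −40 to 60 °C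
Reagents that add atoms: none
Why: n-BuLi removes a proton from the benzylic OCH2 group of 6 and the α-oxy benzyl carbanion undergoes a suprafacial [2,3]-Wittig rearrangement through a five-membered envelope transition state, which forms the C-2–C-3 bond and releases alkoxide 7; in the presence of potassium ions this oxygen adds to the ortho C–F carbon and fluoride leaves (SNAr), which forms the O-1–C-7a bond. Both halves are known reaction types on their own substrate classes, the [2,3]-Wittig rearrangement of allyl benzyl ethers with 1,3-chirality transfer and the cyclisation of 2-(2-fluoroaryl)ethoxides to 2,3-dihydrobenzofurans, here run in sequence in one flask. Ring C closes 5-exo at the sp2 C–F carbon through a Meisenheimer adduct, and the sigmatropic step closes no ring. C-3 is controlled by the (S)-carbinol centre, because allylic 1,3-strain in the (Z)-alkene keeps its methyl group away from the aryl group, so the C–O bond leaves from, and the carbanion adds to, one face only and an (E)-propenyl group results; C-2 is controlled by the (Z)-alkene geometry, which places the trimethoxyphenyl group exo in the envelope and should give the syn alkoxide, and syn corresponds to the 2,3-trans ring. The step needs lithiation at the benzylic CH2 and not at the allylic methine or on the rings, and [2,3] in preference to [1,2] shift: the same allylic strain holds the methine C–H in the alkene plane where it is not acidified, ring B has no hydrogen ortho to fluorine (no aryne, no ortho-lithiation there), and −78 °C favours the concerted pathway. KN(SiMe3)2 is chosen as potassium source because it is too weak a base to deprotonate the doubly activated C-3–H of 8, so the propenyl double bond should not migrate during ring closure.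

Step 5
Reactants: 8 (2R,3R)-7-methoxy-3-[(1E)-prop-1-en-1-yl]-2-(3,4,5-trimethoxyphenyl)-2,3-dihydro-1-benzofuran
Product: 10 [(2R,3S)-7-methoxy-2-(3,4,5-trimethoxyphenyl)-2,3-dihydro-1-benzofuran-3-yl]methanol, via aldehyde 9 (not isolated)
Conditions: O3 (to the Sudan Red 7B end point), CH2Cl2/MeOH, −78 °C; then NaBH4, −78 to 0 °C
Reagents that add atoms: ozone, [O-][O+]=O
Why: Ozonolysis with reductive NaBH4 work-up cleaves the only C=C bond and reduces the aldehyde in the same flask, and C-3 keeps its configuration because the transient α-aryl aldehyde already has the thermodynamically preferred 2,3-trans arrangement (the change of descriptor at C-3 is only a priority change).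

Step 6
Reactants: 10 [(2R,3S)-7-methoxy-2-(3,4,5-trimethoxyphenyl)-2,3-dihydro-1-benzofuran-3-yl]methanol; 11 (2E)-3-iodoprop-2-en-1-ol
Product: 13 (-)-(7R,8S,7'E)-3,4,5,5'-tetramethoxy-4',7-epoxy-8,3'-neolign-7'-ene-9,9'-diol, via bis(boronate) 12 (not isolated)
Conditions: [Ir(cod)(OMe)]2 (1.5 mol%), 4,4'-di-tert-butyl-2,2'-bipyridine (3 mol%), B2pin2, THF, 70 °C; then 11, Pd(dppf)Cl2 (5 mol%), K3PO4, H2O, 60 °C
Reagents that add atoms: bis(pinacolato)diboron, CC1(C)OB(OC1(C)C)B1OC(C)(C)C(C)(C)O1 (supplies the two boryl groups of 12; none of its atoms remain in 13)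
Why: Iridium-catalysed C–H borylation is sterically controlled and should select C-5–H, the only arene C–H without an ortho substituent (the hydroxyl is O-borylated transiently), and the one-pot Suzuki–Miyaura coupling with vinyl iodide 11 retains the (E) geometry and hydrolyses the O–B bond, so no stereocentre is touched.

Compound list
1 | 1-bromo-2-fluoro-3-methoxybenzene | COc1cccc(Br)c1F | starting material
2 | (2S)-but-3-yn-2-ol | C[C@H](O)C#C | starting material
3 | (2S)-4-(2-fluoro-3-methoxyphenyl)but-3-yn-2-ol | C[C@H](O)C#Cc1cccc(OC)c1F | intermediate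
4 | 5-(chloromethyl)-1,2,3-trimethoxybenzene | COc1cc(CCl)cc(OC)c1OC | starting material
5 | 5-({[(2S)-4-(2-fluoro-3-methoxyphenyl)but-3-yn-2-yl]oxy}methyl)-1,2,3-trimethoxybenzene | C[C@H](OCc1cc(OC)c(OC)c(OC)c1)C#Cc1cccc(OC)c1F | intermediate
6 | 5-({[(2S,3Z)-4-(2-fluoro-3-methoxyphenyl)but-3-en-2-yl]oxy}methyl)-1,2,3-trimethoxybenzene | C[C@H](OCc1cc(OC)c(OC)c(OC)c1)/C=C\c1cccc(OC)c1F | intermediate
7 | lithium (1R,2R,3E)-2-(2-fluoro-3-methoxyphenyl)-1-(3,4,5-trimethoxyphenyl)pent-3-en-1-olate | [Li+].COc1cc([C@H]([O-])[C@H](/C=C/C)c2cccc(OC)c2F)cc(OC)c1OC | intermediate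
8 | (2R,3R)-7-methoxy-3-[(1E)-prop-1-en-1-yl]-2-(3,4,5-trimethoxyphenyl)-2,3-dihydro-1-benzofuran | COc1cc([C@@H]2Oc3c(OC)cccc3[C@H]2/C=C/C)cc(OC)c1OC | intermediate
9 | (2R,3R)-7-methoxy-2-(3,4,5-trimethoxyphenyl)-2,3-dihydro-1-benzofuran-3-carbaldehyde | COc1cc([C@@H]2Oc3c(OC)cccc3[C@H]2C=O)cc(OC)c1OC | intermediate
10 | [(2R,3S)-7-methoxy-2-(3,4,5-trimethoxyphenyl)-2,3-dihydro-1-benzofuran-3-yl]methanol | COc1cc([C@@H]2Oc3c(OC)cccc3[C@H]2CO)cc(OC)c1OC | intermediate
11 | (2E)-3-iodoprop-2-en-1-ol | OC/C=C/I | starting material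
12 | 2-[(2R,3S)-7-methoxy-3-{[(4,4,5,5-tetramethyl-1,3,2-dioxaborolan-2-yl)oxy]methyl}-2-(3,4,5-trimethoxyphenyl)-2,3-dihydro-1-benzofuran-5-yl]-4,4,5,5-tetramethyl-1,3,2-dioxaborolane | COc1cc([C@@H]2Oc3c(OC)cc(B4OC(C)(C)C(C)(C)O4)cc3[C@H]2COB5OC(C)(C)C(C)(C)O5)cc(OC)c1OC | intermediate
13 | (-)-(7R,8S,7'E)-3,4,5,5'-tetramethoxy-4',7-epoxy-8,3'-neolign-7'-ene-9,9'-diol | COc1cc([C@@H]2Oc3c(OC)cc(/C=C/CO)cc3[C@H]2CO)cc(OC)c1OC | target

Total step count: 6. Longest linear sequence: 6 steps (from 1 or 2 to 13).

Steps most likely to fail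

Step 4. Fluoride displacement on the unactivated, electron-rich ring B may be slower than base-induced migration of the propenyl double bond into conjugation. Partial ring lithiation of the trimethoxyphenyl group or a [1,2]-shift may erode the rearrangement. A lower syn preference would show up as the 2,3-cis isomer of 8, to be removed by chromatography at that stage. The fallback decouples the two bond formations and closes ring C by palladium-catalysed etherification instead of SNAr; it sets out from 2 and 4. Sonogashira coupling of 2 with 1-bromo-2-chloro-3-methoxybenzene F1 (chemoselective at bromine) should give (2S)-4-(2-chloro-3-methoxyphenyl)but-3-yn-2-ol F2. O-Benzylation with 4 (NaH, Bu4NI) should give 5-({[(2S)-4-(2-chloro-3-methoxyphenyl)but-3-yn-2-yl]oxy}methyl)-1,2,3-trimethoxybenzene F3, and Lindlar reduction should give 5-({[(2S,3Z)-4-(2-chloro-3-methoxyphenyl)but-3-en-2-yl]oxy}methyl)-1,2,3-trimethoxybenzene F4. Treatment with n-BuLi (THF, −78 °C, aryl chloride inert) and aqueous quench should give the [2,3]-Wittig product alone, (1R,2R,3E)-2-(2-chloro-3-methoxyphenyl)-1-(3,4,5-trimethoxyphenyl)pent-3-en-1-ol F5. Intramolecular Pd-catalysed C–O coupling (Pd(OAc)2, 2-(di-tert-butylphosphino)-1,1'-binaphthyl, Cs2CO3, toluene, 80 °C), a weak-base etherification that preserves secondary carbinol centres, should then close ring C and return to the route at 8.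

Step 6. Regiocontrol of the C–H borylation may be incomplete (attack next to the methoxy group), and the electron-rich boronate may protodeboronate in the aqueous coupling stage with the unprotected iodoallylic alcohol. The fallback sets out from 10. Borylation as in step 6 followed by methanol work-up and chromatography (which also removes minor regioisomers) should give [(2R,3S)-7-methoxy-5-(4,4,5,5-tetramethyl-1,3,2-dioxaborolan-2-yl)-2-(3,4,5-trimethoxyphenyl)-2,3-dihydro-1-benzofuran-3-yl]methanol F6. Base-free oxidative Heck coupling with methyl acrylate (Pd(OAc)2, 2,9-dimethyl-1,10-phenanthroline, O2, DMF, 50 °C) should give methyl (2E)-3-[(2R,3S)-3-(hydroxymethyl)-7-methoxy-2-(3,4,5-trimethoxyphenyl)-2,3-dihydro-1-benzofuran-5-yl]prop-2-enoate F7. Reduction with i-Bu2AlH (CH2Cl2, −78 °C) should then give 13.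

Step 5. Ozone may over-oxidise the two electron-rich arenes or the benzylic ether C–H before the alkene is fully consumed. The fallback sets out from 8 and avoids ozone. Dihydroxylation (OsO4 cat., N-methylmorpholine N-oxide, acetone/H2O) should give 1-[(2R,3S)-7-methoxy-2-(3,4,5-trimethoxyphenyl)-2,3-dihydro-1-benzofuran-3-yl]propane-1,2-diol F8 as a mixture of the two syn-diol diastereomers. Glycol cleavage with NaIO4 (THF/H2O) should give aldehyde 9, which is reduced with NaBH4 to 10 as in step 5.

Further compounds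
F1 | step 4 | 1-bromo-2-chloro-3-methoxybenzene | COc1cccc(Br)c1Cl
F2 | step 4 | (2S)-4-(2-chloro-3-methoxyphenyl)but-3-yn-2-ol | C[C@H](O)C#Cc1cccc(OC)c1Cl
F3 | step 4 | 5-({[(2S)-4-(2-chloro-3-methoxyphenyl)but-3-yn-2-yl]oxy}methyl)-1,2,3-trimethoxybenzene | C[C@H](OCc1cc(OC)c(OC)c(OC)c1)C#Cc1cccc(OC)c1Cl
F4 | step 4 | 5-({[(2S,3Z)-4-(2-chloro-3-methoxyphenyl)but-3-en-2-yl]oxy}methyl)-1,2,3-trimethoxybenzene | C[C@H](OCc1cc(OC)c(OC)c(OC)c1)/C=C\c1cccc(OC)c1Cl
F5 | step 4 | (1R,2R,3E)-2-(2-chloro-3-methoxyphenyl)-1-(3,4,5-trimethoxyphenyl)pent-3-en-1-ol | COc1cc([C@H](O)[C@H](/C=C/C)c2cccc(OC)c2Cl)cc(OC)c1OC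
F6 | step 6 | [(2R,3S)-7-methoxy-5-(4,4,5,5-tetramethyl-1,3,2-dioxaborolan-2-yl)-2-(3,4,5-trimethoxyphenyl)-2,3-dihydro-1-benzofuran-3-yl]methanol | COc1cc([C@@H]2Oc3c(OC)cc(B4OC(C)(C)C(C)(C)O4)cc3[C@H]2CO)cc(OC)c1OC
F7 | step 6 | methyl (2E)-3-[(2R,3S)-3-(hydroxymethyl)-7-methoxy-2-(3,4,5-trimethoxyphenyl)-2,3-dihydro-1-benzofuran-5-yl]prop-2-enoate | COc1cc([C@@H]2Oc3c(OC)cc(/C=C/C(=O)OC)cc3[C@H]2CO)cc(OC)c1OC
F8 | step 5 | 1-[(2R,3S)-7-methoxy-2-(3,4,5-trimethoxyphenyl)-2,3-dihydro-1-benzofuran-3-yl]propane-1,2-diol (syn diol, both facial diastereomers) | COc1cc([C@@H]2Oc3c(OC)cccc3[C@H]2C(O)C(C)O)cc(OC)c1OC
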